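Ring A (carboxylic acid ring) and ring B (acyl ring) are the same 2,4-dioxygenated 6-(2-oxoheptyl)benzoate, so one arene serves both. Ring B is disconnected at C3–C4 and C5–C6. The feature exploited is its pattern of ester at C1, oxygen at C2 and C4, hydrogen at C3 and C5 and chain at C6. C1, C2, C3 and C6 are C5, C4, C3 and C6 of a 2-pyrone-5-carboxylate; C4 and C5 are the carbons of a ketene acetal. In one operation, inverse-demand (4+2) cycloaddition, CO2 loss and benzyl alcohol loss convert pyrone 14, which already carries ester, C4 benzyloxy group and ketal-masked chain, into benzoate 17.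

Key step: step 8

Remark: ring positions count from the carboxyl-bearing carbon (C1) of each ring; ethyl 3-oxooctanoate 5 and prop-2-enyl hydrogen malonate 8 are taken as catalogue compounds; the target has no stereocentre.

Design: the ketal enters with the β-keto ester, so no free 2-oxoheptyl ketone ever sits beside an ester it could lactonise onto. Benzoate 17 supplies both rings. The ketals are opened before, not after, the final hydrogenolysis.

Step 1
Reactants: 1 2-bromo-1,1-diethoxyethane; 2 benzyl alcohol
Product: 3 2-bromo-1,1-bis(benzyloxy)ethane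
Conditions: 2 (2.2 equiv), p-TsOH·H2O (cat.), neat, 110–120 °C, EtOH distilled off; K2CO3 quench
Reagents that add atoms: none
Why: Acid-catalysed transacetalisation is an equilibrium that is pulled to the dibenzyl acetal by distilling out the far more volatile ethanol, and the primary bromide is inert to these conditions.

Step 2
Reactants: 3 2-bromo-1,1-bis(benzyloxy)ethane
Product: 4 1,1-bis(benzyloxy)ethene
Conditions: KOtBu, THF, 0 °C to rt; filtration, short-path distillation under high vacuum from K2CO3
Reagents that add atoms: none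
Why: E2 dehydrobromination of a 2-bromoacetal by a hindered alkoxide is the standard entry to ketene acetals, because the acetal C–H is the only β-hydrogen and tert-butoxide is too bulky to substitute.

Step 3
Reactants: 5 ethyl 3-oxooctanoate
Product: 6 ethyl (2-pentyl-1,3-dioxolan-2-yl)acetate
Conditions: HOCH2CH2OH, p-TsOH·H2O (cat.), toluene, Dean–Stark, reflux
Reagents that add atoms: ethane-1,2-diol, OCCO
Why: Acid-catalysed ketalisation with azeotropic removal of water works routinely on the ketone of β-keto esters, the ester carbonyl being unreactive.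

Step 4
Reactants: 6 ethyl (2-pentyl-1,3-dioxolan-2-yl)acetate
Product: 7 (2-pentyl-1,3-dioxolan-2-yl)acetic acid
Conditions: NaOH, EtOH–H2O, rt; cold 1 M HCl to pH 4
Reagents that add atoms: sodium hydroxide, [Na+].[OH-]
Why: Saponification (acyl–oxygen cleavage by hydroxide) leaves the base-stable dioxolane untouched, and acidification only to pH 4 in the cold keeps it intact.

Step 5
Reactants: 7 (2-pentyl-1,3-dioxolan-2-yl)acetic acid; 8 prop-2-enyl hydrogen malonate
Product: 10 prop-2-enyl 3-oxo-4-(2-pentyl-1,3-dioxolan-2-yl)butanoate, via acyl imidazolide 9 (not isolated)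
Conditions: CDI, THF, rt; then 8, MgCl2, Et3N, THF–MeCN, rt to 40 °C; cold aq citric acid
Reagents that add atoms: 1,1'-carbonyldiimidazole, O=C(n1ccnc1)n1ccnc1 (its imidazolyl group stays only in 9)
Why: Masamune–Brooks homologation, in which the acyl imidazolide acylates the magnesium enolate of the malonic half ester and decarboxylation gives the β-keto ester under nearly neutral conditions that neither open the ketal nor trigger β-elimination of its oxygen.

Step 6
Reactants: 10 prop-2-enyl 3-oxo-4-(2-pentyl-1,3-dioxolan-2-yl)butanoate; 11 methyl 3-chloro-3-oxopropanoate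
Product: 13 prop-2-enyl 4-hydroxy-2-oxo-6-[(2-pentyl-1,3-dioxolan-2-yl)methyl]-2H-pyran-5-carboxylate, via C-acylated tricarbonyl diester 12 (not isolated)
Conditions: MgCl2, pyridine, CH2Cl2, 0 °C to rt; cold pH 5 buffer wash, solvent swap; DBU, 4 Å MS, toluene, 80 °C; cold aq citric acid
Reagents that add atoms: none
Why: MgCl2–pyridine soft enolisation directs the acid chloride to C2 of the chelated β-keto ester (C-acylation), and DBU then closes the enol oxygen of the chain ketone onto the methyl ester in the lactonisation by which 3,5-dioxo esters give 4-hydroxy-2-pyrones, the only six-membered closure open to 12, driven by formation of the acidic hydroxypyrone salt and free of acid that could harm the ketal.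

Step 7
Reactants: 13 prop-2-enyl 4-hydroxy-2-oxo-6-[(2-pentyl-1,3-dioxolan-2-yl)methyl]-2H-pyran-5-carboxylate; 2 benzyl alcohol
Product: 14 prop-2-enyl 4-(benzyloxy)-2-oxo-6-[(2-pentyl-1,3-dioxolan-2-yl)methyl]-2H-pyran-5-carboxylate
Conditions: PPh3, DIAD, THF, 0 °C to rt
Reagents that add atoms: none
Why: Mitsunobu etherification suits the acidic vinylogous carboxylic acid OH of a 4-hydroxy-2-pyrone, alkylates O4 in preference to C3 or the lactone oxygen, and is free of the base that could open the ketal by elimination from the acidic C6 methylene.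

Step 8
Reactants: 14 prop-2-enyl 4-(benzyloxy)-2-oxo-6-[(2-pentyl-1,3-dioxolan-2-yl)methyl]-2H-pyran-5-carboxylate; 4 1,1-bis(benzyloxy)ethene
Product: 17 prop-2-enyl 2,4-bis(benzyloxy)-6-[(2-pentyl-1,3-dioxolan-2-yl)methyl]benzoate, via bridged bicyclic lactone 15 (not isolated), via cyclohexadiene ketal 16 (not isolated)
Conditions: 4 (4 equiv), BHT (trace), toluene (ca. 1 M), sealed tube, 110 °C; then DBU (0.3 equiv), 60 °C
Reagents that add atoms: none
Why: The HOMO of ketene acetal 4, concentrated on its CH2 carbon, meets the LUMO of pyrone 14 at C6, the position β to the C5 ester and at the far end of the dienyl lactone, so the C6–CH2 bond (ring B C6–C5) leads and the acetal carbon closes onto C3 (ring B C3–C4), either in one asynchronous (4+2) event or through a short-lived dibenzyloxycarbenium/dienolate pair. The closest known reaction type is the inverse-electron-demand Diels–Alder reaction of alkyl 2-pyrone-5-carboxylates with ketene acetals, which gives 4-alkoxybenzoates after loss of CO2 and alcohol. The six-membered carbocycle is closed by intermolecular cycloaddition to lactone-bridged 15, retro-(4+2) extrusion of CO2 leaves cyclohexadiene 16, and 1,2-elimination of benzyl alcohol across C4/C5, completed by DBU through the vinylogous ester enolate, makes ring B aromatic. The bridgehead centres of 15 are transient and racemic, and no stereocentre survives. Only regioselectivity is needed: the C5 ester makes pyrone C6 the electrophilic terminus and the C4 benzyloxy group makes C3 the nucleophilic one, so both substituents place the new oxygen para to the ester. The C4 donor and the branched C6 substituent slow the reaction, which is answered by excess 4 (part of it is consumed by the liberated benzyl alcohol), high concentration and a ceiling of 110 °C that spares 4 from thermal benzyl migration.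

Step 9
Reactants: 17 prop-2-enyl 2,4-bis(benzyloxy)-6-[(2-pentyl-1,3-dioxolan-2-yl)methyl]benzoate
Product: 18 2,4-bis(benzyloxy)-6-[(2-pentyl-1,3-dioxolan-2-yl)methyl]benzoic acid
Conditions: Pd(PPh3)4 (5 mol %), morpholine, THF, rt; cold aq citric acid
Reagents that add atoms: none
Why: Tsuji–Trost-type deallylation, in which zerovalent palladium ionises the allyl–oxygen bond and morpholine captures the π-allyl unit, so the doubly ortho-substituted ester is cleaved without attack at its shielded carbonyl and without touching benzyl ethers or ketal.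

Step 10
Reactants: 18 2,4-bis(benzyloxy)-6-[(2-pentyl-1,3-dioxolan-2-yl)methyl]benzoic acid
Product: 20 benzyl 2,4-dihydroxy-6-[(2-pentyl-1,3-dioxolan-2-yl)methyl]benzoate, via dihydroxy acid 19 (not isolated)
Conditions: H2 (1 atm), 10% Pd/C, THF–DMF, rt; N2 purge, filtration; then KHCO3, BnBr, rt
Reagents that add atoms: benzyl bromide, BrCc1ccccc1
Why: Catalytic hydrogenolysis removes both aryl benzyl ethers, and hydrogencarbonate then deprotonates only the carboxylic acid, whose SN2 reaction with benzyl bromide gives the ester while the phenols stay free and the decarboxylation-prone acid 19 is never stored.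

Step 11
Reactants: 18 2,4-bis(benzyloxy)-6-[(2-pentyl-1,3-dioxolan-2-yl)methyl]benzoic acid; 20 benzyl 2,4-dihydroxy-6-[(2-pentyl-1,3-dioxolan-2-yl)methyl]benzoate
Product: 21 benzyl 4-({2,4-bis(benzyloxy)-6-[(2-pentyl-1,3-dioxolan-2-yl)methyl]benzoyl}oxy)-2-hydroxy-6-[(2-pentyl-1,3-dioxolan-2-yl)methyl]benzoate
Conditions: DCC, DMAP (cat.), CH2Cl2, 0 °C to rt
Reagents that add atoms: none
Why: Steglich esterification through the O-acylisourea and the acylpyridinium ion couples the hindered acid with the C4 hydroxyl of ring A, the only reactive phenol because the C2 hydroxyl is held in a hydrogen bond to the adjacent ester carbonyl, while the ketal keeps the activated acid from forming an enol lactone.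

Step 12
Reactants: 21 benzyl 4-({2,4-bis(benzyloxy)-6-[(2-pentyl-1,3-dioxolan-2-yl)methyl]benzoyl}oxy)-2-hydroxy-6-[(2-pentyl-1,3-dioxolan-2-yl)methyl]benzoate
Product: 22 benzyl 4-{[2,4-bis(benzyloxy)-6-(2-oxoheptyl)benzoyl]oxy}-2-hydroxy-6-(2-oxoheptyl)benzoate
Conditions: p-TsOH·H2O (cat.), acetone–H2O (10:1), rt; NaHCO3 quench
Reagents that add atoms: water, O
Why: Acid-catalysed ketal hydrolysis with exchange into acetone frees both ketones at room temperature, and doing it before debenzylation means that no free carboxyl group is present to add to the new carbonyl groups.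

Step 13
Reactants: 22 benzyl 4-{[2,4-bis(benzyloxy)-6-(2-oxoheptyl)benzoyl]oxy}-2-hydroxy-6-(2-oxoheptyl)benzoate
Product: 23 4-{[2,4-dihydroxy-6-(2-oxoheptyl)benzoyl]oxy}-2-hydroxy-6-(2-oxoheptyl)benzoic acid
Conditions: H2 (1 atm), 10% Pd/C, EtOAc, rt
Reagents that add atoms: none
Why: Neutral hydrogenolysis over Pd/C cleaves the benzyl ester and both benzyl ethers at once and leaves the saturated ketones and the aryl ester bond alone, so the acid-sensitive keto acid is released in the last, non-acidic step.

Compound list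
1 | 2-bromo-1,1-diethoxyethane | CCOC(CBr)OCC | starting material
2 | benzyl alcohol | OCc1ccccc1 | starting material
3 | 2-bromo-1,1-bis(benzyloxy)ethane | BrCC(OCc1ccccc1)OCc1ccccc1 | intermediate
4 | 1,1-bis(benzyloxy)ethene | C=C(OCc1ccccc1)OCc1ccccc1 | intermediate
5 | ethyl 3-oxooctanoate | CCCCCC(=O)CC(=O)OCC | starting material
6 | ethyl (2-pentyl-1,3-dioxolan-2-yl)acetate | CCCCCC1(CC(=O)OCC)OCCO1 | intermediate
7 | (2-pentyl-1,3-dioxolan-2-yl)acetic acid | CCCCCC1(CC(=O)O)OCCO1 | intermediate
8 | prop-2-enyl hydrogen malonate | C=CCOC(=O)CC(=O)O | starting material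
9 | 1-(imidazol-1-yl)-2-(2-pentyl-1,3-dioxolan-2-yl)ethan-1-one (not isolated) | CCCCCC1(CC(=O)n2ccnc2)OCCO1 | intermediate
10 | prop-2-enyl 3-oxo-4-(2-pentyl-1,3-dioxolan-2-yl)butanoate | C=CCOC(=O)CC(=O)CC1(CCCCC)OCCO1 | intermediate
11 | methyl 3-chloro-3-oxopropanoate | COC(=O)CC(=O)Cl | starting material
12 | 5-methyl 1-prop-2-enyl 3-oxo-2-[(2-pentyl-1,3-dioxolan-2-yl)acetyl]pentanedioate (not isolated; enolised, methine configurationally labile) | C=CCOC(=O)C(C(=O)CC(=O)OC)C(=O)CC1(CCCCC)OCCO1 | intermediate
13 | prop-2-enyl 4-hydroxy-2-oxo-6-[(2-pentyl-1,3-dioxolan-2-yl)methyl]-2H-pyran-5-carboxylate | C=CCOC(=O)C1=C(CC2(CCCCC)OCCO2)OC(=O)C=C1O | intermediate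
14 | prop-2-enyl 4-(benzyloxy)-2-oxo-6-[(2-pentyl-1,3-dioxolan-2-yl)methyl]-2H-pyran-5-carboxylate | C=CCOC(=O)C1=C(CC2(CCCCC)OCCO2)OC(=O)C=C1OCc1ccccc1 | intermediate
15 | prop-2-enyl 5,8,8-tris(benzyloxy)-3-oxo-1-[(2-pentyl-1,3-dioxolan-2-yl)methyl]-2-oxabicyclo[2.2.2]oct-5-ene-6-carboxylate (not isolated; racemic, bridgeheads fixed relative to each other by the bicycle) | O=C1OC2(CC3(CCCCC)OCCO3)CC(OCc3ccccc3)(OCc3ccccc3)C1C(OCc1ccccc1)=C2C(=O)OCC=C | intermediate
16 | prop-2-enyl 4,4,6-tris(benzyloxy)-2-[(2-pentyl-1,3-dioxolan-2-yl)methyl]cyclohexa-1,5-diene-1-carboxylate (not isolated) | C=CCOC(=O)C1=C(CC2(CCCCC)OCCO2)CC(OCc2ccccc2)(OCc2ccccc2)C=C1OCc1ccccc1 | intermediate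
17 | prop-2-enyl 2,4-bis(benzyloxy)-6-[(2-pentyl-1,3-dioxolan-2-yl)methyl]benzoate | C=CCOC(=O)c1c(OCc2ccccc2)cc(OCc2ccccc2)cc1CC1(CCCCC)OCCO1 | intermediate
18 | 2,4-bis(benzyloxy)-6-[(2-pentyl-1,3-dioxolan-2-yl)methyl]benzoic acid | O=C(O)c1c(OCc2ccccc2)cc(OCc2ccccc2)cc1CC1(CCCCC)OCCO1 | intermediate
19 | 2,4-dihydroxy-6-[(2-pentyl-1,3-dioxolan-2-yl)methyl]benzoic acid (not isolated) | O=C(O)c1c(O)cc(O)cc1CC1(CCCCC)OCCO1 | intermediate
20 | benzyl 2,4-dihydroxy-6-[(2-pentyl-1,3-dioxolan-2-yl)methyl]benzoate | O=C(OCc1ccccc1)c1c(O)cc(O)cc1CC1(CCCCC)OCCO1 | intermediate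
21 | benzyl 4-({2,4-bis(benzyloxy)-6-[(2-pentyl-1,3-dioxolan-2-yl)methyl]benzoyl}oxy)-2-hydroxy-6-[(2-pentyl-1,3-dioxolan-2-yl)methyl]benzoate | O=C(OCc1ccccc1)c1c(O)cc(OC(=O)c2c(OCc3ccccc3)cc(OCc3ccccc3)cc2CC2(CCCCC)OCCO2)cc1CC1(CCCCC)OCCO1 | intermediate
22 | benzyl 4-{[2,4-bis(benzyloxy)-6-(2-oxoheptyl)benzoyl]oxy}-2-hydroxy-6-(2-oxoheptyl)benzoate | O=C(OCc1ccccc1)c1c(O)cc(OC(=O)c2c(OCc3ccccc3)cc(OCc3ccccc3)cc2CC(=O)CCCCC)cc1CC(=O)CCCCC | intermediate
23 | 4-{[2,4-dihydroxy-6-(2-oxoheptyl)benzoyl]oxy}-2-hydroxy-6-(2-oxoheptyl)benzoic acid | CCCCCC(=O)Cc1cc(OC(=O)c2c(O)cc(O)cc2CC(=O)CCCCC)cc(O)c1C(=O)O | target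

Total step count: 13. Longest linear sequence: 11 (steps 3 to 13).

Steps most likely to fail

**Step 8.** The cycloaddition may be too slow, because the C4 donor raises the pyrone LUMO and C6 is crowded. Thermal benzyl migration or oligomerisation of the ketene acetal, or a stepwise addition that ends in opening of the pyrone ring, could then take over.

The fallback builds ring B by an ionic polyketide-type aromatisation. It sets out from acid 7 (through imidazolide 9) and rejoins the route at 17.
- Commercial 2,2,6-trimethyl-4H-1,3-dioxin-4-one is acetylated at its methyl group (LiN(SiMe3)2, acetyl chloride, THF, −78 °C) to 2,2-dimethyl-6-(2-oxopropyl)-4H-1,3-dioxin-4-one F1.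
- The dianion of F1 (LiN(iPr)2, 2 equiv, THF, −78 °C) is acylated by 9 to 6-[2,4-dioxo-5-(2-pentyl-1,3-dioxolan-2-yl)pentyl]-2,2-dimethyl-4H-1,3-dioxin-4-one F2.
- Heating F2 with prop-2-en-1-ol in toluene at 110 °C expels acetone, and the acylketene is trapped as prop-2-enyl 3,5,7-trioxo-8-(2-pentyl-1,3-dioxolan-2-yl)octanoate F3.
- Cs2CO3 and then AcOH bring about the C2-to-C7 aldol condensation and dehydration to prop-2-enyl 2,4-dihydroxy-6-[(2-pentyl-1,3-dioxolan-2-yl)methyl]benzoate F4.
- BnBr and K2CO3 in DMF convert F4 into 17.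

**Step 6.** Three processes may erode the yield: ketene formation from the half-ester chloride, O-acylation, and retro-Claisen cleavage of the tricarbonyl by liberated methanol, which competes with a slow lactonisation of the well-stabilised anion.

The fallback replaces the base-mediated two-stage assembly by a double acylation with a bis(acid chloride) at low temperature. It sets out from 10 and rejoins at 13.
- Me3SiCl and Et3N convert 10 into prop-2-enyl (Z)-4-(2-pentyl-1,3-dioxolan-2-yl)-3-(trimethylsilyloxy)but-2-enoate F5.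
- F5 is treated with malonyl dichloride in Et2O from −78 °C to rt, with 2,6-di-tert-butylpyridine as proton trap.
- C-acylation releases the silyl group. The remaining acid chloride terminus acylates the enol oxygen at once, which closes the hydroxypyrone.

**Step 12.** Once the ketones are free, acid-catalysed enolisation of the ring B ketone and attack of the enol oxygen on the neighbouring aryl ester carbonyl may cut the bond between the rings. The same process may occur at the ring A ester.

The fallback reverses the order of deprotection. It sets out from 21 and rejoins at 23.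
- Hydrogenolysis (H2, 10% Pd/C, EtOAc) gives 4-({2,4-dihydroxy-6-[(2-pentyl-1,3-dioxolan-2-yl)methyl]benzoyl}oxy)-2-hydroxy-6-[(2-pentyl-1,3-dioxolan-2-yl)methyl]benzoic acid F6.
- In F6 the ring B C2 hydroxyl is hydrogen-bonded to the inter-ring carbonyl and lowers its electrophilicity.
- The ketals are then opened in acetone–water at 40 °C with no added acid, the substrate's own carboxyl group being the only proton source.

Further compounds
F1 | step 8 | 2,2-dimethyl-6-(2-oxopropyl)-4H-1,3-dioxin-4-one | CC(=O)CC1=CC(=O)OC(C)(C)O1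
F2 | step 8 | 6-[2,4-dioxo-5-(2-pentyl-1,3-dioxolan-2-yl)pentyl]-2,2-dimethyl-4H-1,3-dioxin-4-one | CCCCCC1(CC(=O)CC(=O)CC2=CC(=O)OC(C)(C)O2)OCCO1
F3 | step 8 | prop-2-enyl 3,5,7-trioxo-8-(2-pentyl-1,3-dioxolan-2-yl)octanoate | C=CCOC(=O)CC(=O)CC(=O)CC(=O)CC1(CCCCC)OCCO1
F4 | step 8 | prop-2-enyl 2,4-dihydroxy-6-[(2-pentyl-1,3-dioxolan-2-yl)methyl]benzoate | C=CCOC(=O)c1c(O)cc(O)cc1CC1(CCCCC)OCCO1
F5 | step 6 | prop-2-enyl (Z)-4-(2-pentyl-1,3-dioxolan-2-yl)-3-(trimethylsilyloxy)but-2-enoate | C=CCOC(=O)/C=C(/CC1(CCCCC)OCCO1)O[Si](C)(C)C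
F6 | step 12 | 4-({2,4-dihydroxy-6-[(2-pentyl-1,3-dioxolan-2-yl)methyl]benzoyl}oxy)-2-hydroxy-6-[(2-pentyl-1,3-dioxolan-2-yl)methyl]benzoic acid | O=C(O)c1c(O)cc(OC(=O)c2c(O)cc(O)cc2CC2(CCCCC)OCCO2)cc1CC1(CCCCC)OCCO1
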